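The numbers in the tables were computed for an exercise.

**The charges.** Elm held 200 mM of starting material, cedar twice that and ash 100 mM, so I counted each flask in shares of its own charge.

| setting | elm | cedar | larch | ash |
|---|---|---|---|---|
| starting material | 200 mM | 400 mM | 200 mM | 100 mM |
| free catalyst | 1.00 mM | 1.00 mM | 0.500 mM | 1.00 mM |
| time |  |  |  | 18 min |

| run | time / min | [product] / mM |
|---|---|---|
| elm run | 1.4 | 9.8 |
| elm run | 4.2 | 23.0 |
| elm run | 7.9 | 43.6 |
| elm run | 13 | 64.5 |
| elm run | 18 | 76.3 |
| cedar run | 1.4 | 11.9 |
| cedar run | 4.2 | 33.8 |
| cedar run | 7.9 | 63.2 |
| cedar run | 13 | 94.4 |
| cedar run | 18 | 118.6 |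
| larch run | 1.4 | 3.3 |
| larch run | 4.2 | 12.8 |
| larch run | 7.9 | 25.6 |
| larch run | 13 | 37.9 |
| larch run | 18 | 51.3 |

(each reading ± 2 mM)

1. the exponent of [starting material] in the starting rate at the charge of the elm run (at the point where two percent of the starting material have become product) (one fixed amount of product, the same in the runs compared)
2. the exponent of [free catalyst] in the starting rate at the charge of the elm run (at the point where two percent of the starting material have become product)
3. product in the ash run at 18 min, as a share of the starting material charged

- Overall: starting material -> product, with free catalyst as catalyst.
- Constant volume, constant temperature.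
- The analysis sees a species whether free or bound.
- An order is taken over about fifteen percent of the charge, up and down.

**First minutes.** At 1.4 min elm stood at 4.90 % of its charge, but the scatter was 20.4 % of that reading, so I drew no ratio there.

**The middle.** At a quarter of elm's charge the same scatter is 4.00 % of the amount, a smaller part, so I read there. Between neighbouring readings, elm reached that share at 9.46 min, cedar at 14.2 min and larch at 17.5 min. Cedar's time over elm's is 1.50. I call this the stretch: the factor on the time to one share of the charge when the charge is doubled and the free catalyst stays the same. As a power of the charge it gives a reaction order in starting material of 0.415 over that first part of the run, as a reading. Larch, with half the free catalyst, took 1.85 times elm's time, an order of 0.888 in free catalyst.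

**The end.** Taking the stretch to hold for ash, ash at 18 min stands where elm stands at 27.0 min. Elm's last two readings rise at 2.36 mM min⁻¹, and continuing that line gives 48.7 %. Elm's rise had already slowed from 4.10 mM min⁻¹, so I held that figure as a little high.

**The forecast.** The forecast gave starting orders of 0.58 in starting material and 0.9 in free catalyst and 45 % for ash, noting “That hints at catalyst loss”, and its ash figure stood below mine.

**The result.** The flask gave starting orders of 0.49 in starting material and 1.0 in free catalyst, and ash reached 45.8 %, which is 2.9 percentage points under my figure.

    free catalyst + starting material ⇌ catalyst-substrate complex (188.4 M⁻¹ min⁻¹, 19.44 min⁻¹)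
    catalyst-substrate complex → product + free catalyst (16.74 min⁻¹)
    2 starting material ⇌ idle substrate dimer, settled at all times (1.770 M⁻¹)
    2 free catalyst → 2 spent catalyst (69.00 M⁻¹ min⁻¹)

**Stretch again.** Elm reached half of its charge at 27.8 min, which the stretch moves to 18.5 min for ash, yet ash stood at 45.8 % at 18 min. On cedar the same stretch turns elm's time into 41.7 min, and cedar took 39.6 min.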